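## Retrosynthetic overview

1. The last bond made is C2–C1′, between ring C and ring B. C2 of a chromone is natively electrophilic (a vinylogous ester carbon, the masked CHO of a β-keto aldehyde). Here it is used with reversed polarity as a C2 carbanion (an α-alkoxyvinyl zinc, an acyl anion equivalent) and joined to the equally electrophilic carbon–iodine carbon of a ring B iodophenol.
2. 5,6,7,8-Tetramethoxychromone comes from 2-hydroxy-3,4,5,6-tetramethoxyacetophenone plus one carbon (DMF-DMA). Ring C is therefore closed before the coupling.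
3. The acetophenone comes from 3,4,5-trimethoxyphenol by C-acetylation, bromination of the last ring C–H, and copper-catalysed methoxylation.
4. The iodophenol comes from 1,2,4-trimethoxybenzene. Ortho-lithiation, borylation and oxidation place the 3′-OH, and a transient trifluoroacetate steers iodination to C1′.
5. Rings A and B are bought as benzenes, ring C is formed in step 4, and the three rings are united in the last step. No protecting group is carried through.

Assumption: the target SMILES has no stereocentre, stereogenic axis or stereogenic double bond. Agehoustin C is achiral, so the route delivers the one compound that exists.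

## Route

TMP = 2,2,6,6-tetramethylpiperidide.

**Step 1**
Reactants: 1 3,4,5-trimethoxyphenol
Product: 2 1-(6-hydroxy-2,3,4-trimethoxyphenyl)ethan-1-one
Conditions: Ac2O (1.2 equiv), BF3·OEt2 (co-solvent), 85 °C, 2 h; aq NaOAc
Reagents that add atoms: acetic anhydride, CC(=O)OC(C)=O
Why: This is a Friedel–Crafts/Fries-type C-acetylation in which the two positions ortho to the phenol are equivalent, so a single ketone forms, and its boron chelate is deactivated toward a second acylation.

**Step 2**
Reactants: 2 1-(6-hydroxy-2,3,4-trimethoxyphenyl)ethan-1-one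
Product: 3 1-(3-bromo-2-hydroxy-4,5,6-trimethoxyphenyl)ethan-1-one
Conditions: NBS (1.05 equiv), CH2Cl2, 0 °C to rt
Reagents that add atoms: N-bromosuccinimide, O=C1CCC(=O)N1Br
Why: In this electrophilic aromatic bromination the only remaining ring C–H lies ortho to the phenol and to a methoxy group, so it is brominated much faster than the chelated acetyl group can enolise.

**Step 3**
Reactants: 3 1-(3-bromo-2-hydroxy-4,5,6-trimethoxyphenyl)ethan-1-one
Product: 4 1-(2-hydroxy-3,4,5,6-tetramethoxyphenyl)ethan-1-one
Conditions: NaOMe (28% in MeOH, 8 equiv), CuBr (0.2 equiv), DMF, 110 °C, N2; aq HCl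
Reagents that add atoms: sodium methoxide, [Na+].[O-]C
Why: An Ullmann-type copper-catalysed methoxylation replaces the aryl bromide while the substrate reacts as its sodium phenoxide, which shields the ketone, and acid work-up returns the chelated phenol.

**Step 4**
Reactants: 4 1-(2-hydroxy-3,4,5,6-tetramethoxyphenyl)ethan-1-one
Product: 6 5,6,7,8-tetramethoxy-4H-chromen-4-one, via enaminone 5 (not isolated)
Conditions: DMF-DMA (2 equiv), toluene, 100 °C; evaporate; conc. HCl, CH2Cl2, 40 °C
Reagents that add atoms: N,N-dimethylformamide dimethyl acetal, COC(OC)N(C)C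
Why: Enaminone condensation at the acetyl CH3, then acid-triggered intramolecular oxa-Michael addition and loss of dimethylamine (the enaminone chromone synthesis), closes ring C and leaves C2–H free.

**Step 5**
Reactants: 7 1,2,4-trimethoxybenzene
Product: 10 2,3,6-trimethoxyphenol, via aryllithium 8 (not isolated), via lithium aryltrimethoxyborate 9 (not isolated)
Conditions: n-BuLi (1.1 equiv), THF, 0 °C to rt; B(OMe)3 (1.3 equiv), −78 °C to rt; AcOH, 30% aq H2O2, 0 °C to rt
Reagents that add atoms: hydrogen peroxide, OO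
Why: Directed ortho-metalation removes the proton flanked by two methoxy groups (C3), and borylation–oxidation (1,2-aryl shift from boron to oxygen) turns that carbon–lithium bond into the future 3′-OH.

**Step 6**
Reactants: 10 2,3,6-trimethoxyphenol
Product: 13 3-iodo-2,5,6-trimethoxyphenol, via aryl trifluoroacetate 11 (not isolated), via iodoaryl trifluoroacetate 12 (not isolated)
Conditions: (CF3CO)2O (1.5 equiv), MeCN, 0 °C to rt, 30 min; NIS (1.05 equiv), rt, dark; aq Na2S2O3, then aq NaHCO3/MeOH, rt
Reagents that add atoms: N-iodosuccinimide, O=C1CCC(=O)N1I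
Why: O-Trifluoroacetylation ties up the phenol lone pair, so acid-activated electrophilic aromatic iodination goes to C5 (one ortho and one para methoxy donor) rather than C4 (para to the now electron-poor ester oxygen, one ortho donor), and the labile ester is hydrolysed in the work-up after the oxidant has been quenched.

**Step 7 (key step)**
Reactants: 6 5,6,7,8-tetramethoxy-4H-chromen-4-one; 13 3-iodo-2,5,6-trimethoxyphenol
Product: 17 agehoustin C, 2-(3-hydroxy-2,4,5-trimethoxyphenyl)-5,6,7,8-tetramethoxy-4H-chromen-4-one, via chromon-2-ylzinc chloride 14 (not isolated), via chlorozinc iodophenoxide 15 (not isolated), via chlorozinc flavone phenoxide 16 (not isolated)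
Conditions: flask A: 6, TMPZnCl·LiCl (1.15 equiv, no MgCl2 or BF3 present), THF, 25 °C, 1 h; flask B: 13 (1.1 equiv), TMPZnCl·LiCl (1.1 equiv), THF, 0 °C, 10 min; combine, Pd(OAc)2 (3 mol %), SPhos (6 mol %), 50 °C, 6 h; 1 M HCl work-up
Reagents that add atoms: none
Why: Deprotonative zincation with the Lewis-acid-free TMP-zinc base removes the most acidic vinylic proton (C2–H, next to the ring oxygen), which turns the natively electrophilic vinylogous-ester carbon into an α-alkoxyvinyl/β-acylvinyl carbanion (an acyl anion equivalent), and a Negishi cross-coupling joins it to the electrophilic carbon–iodine carbon of 15, with zinc tolerating the ketone and the phenol riding through as its zinc phenoxide until the acid work-up.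

## Compound list

| No. | Name | SMILES | Role |
|---|---|---|---|
| 1 | 3,4,5-trimethoxyphenol | Oc1cc(OC)c(OC)c(OC)c1 | starting material |
| 2 | 1-(6-hydroxy-2,3,4-trimethoxyphenyl)ethan-1-one | CC(=O)c1c(O)cc(OC)c(OC)c1OC | intermediate |
| 3 | 1-(3-bromo-2-hydroxy-4,5,6-trimethoxyphenyl)ethan-1-one | CC(=O)c1c(O)c(Br)c(OC)c(OC)c1OC | intermediate |
| 4 | 1-(2-hydroxy-3,4,5,6-tetramethoxyphenyl)ethan-1-one | CC(=O)c1c(O)c(OC)c(OC)c(OC)c1OC | intermediate |
| 5 | (E)-3-(dimethylamino)-1-(2-hydroxy-3,4,5,6-tetramethoxyphenyl)prop-2-en-1-one | CN(C)/C=C/C(=O)c1c(O)c(OC)c(OC)c(OC)c1OC | intermediate |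
| 6 | 5,6,7,8-tetramethoxy-4H-chromen-4-one | O=c1ccoc2c(OC)c(OC)c(OC)c(OC)c12 | intermediate |
| 7 | 1,2,4-trimethoxybenzene | COc1ccc(OC)c(OC)c1 | starting material |
| 8 | (2,3,6-trimethoxyphenyl)lithium | [Li]c1c(OC)ccc(OC)c1OC | intermediate |
| 9 | lithium trimethoxy(2,3,6-trimethoxyphenyl)borate | [Li+].CO[B-](OC)(OC)c1c(OC)ccc(OC)c1OC | intermediate |
| 10 | 2,3,6-trimethoxyphenol | Oc1c(OC)c(OC)ccc1OC | intermediate |
| 11 | 2,3,6-trimethoxyphenyl trifluoroacetate | O=C(Oc1c(OC)c(OC)ccc1OC)C(F)(F)F | intermediate |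
| 12 | 3-iodo-2,5,6-trimethoxyphenyl trifluoroacetate | O=C(Oc1c(OC)c(OC)cc(I)c1OC)C(F)(F)F | intermediate |
| 13 | 3-iodo-2,5,6-trimethoxyphenol | Oc1c(OC)c(OC)cc(I)c1OC | intermediate |
| 14 | (5,6,7,8-tetramethoxy-4-oxo-4H-chromen-2-yl)zinc chloride | Cl[Zn]c1cc(=O)c2c(OC)c(OC)c(OC)c(OC)c2o1 | intermediate |
| 15 | chlorozinc 3-iodo-2,5,6-trimethoxyphenoxide | Cl[Zn]Oc1c(OC)c(OC)cc(I)c1OC | intermediate |
| 16 | chlorozinc 2,5,6-trimethoxy-3-(5,6,7,8-tetramethoxy-4-oxo-4H-chromen-2-yl)phenoxide | Cl[Zn]Oc1c(OC)c(OC)cc(-c2cc(=O)c3c(OC)c(OC)c(OC)c(OC)c3o2)c1OC | intermediate |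
| 17 | agehoustin C, 2-(3-hydroxy-2,4,5-trimethoxyphenyl)-5,6,7,8-tetramethoxy-4H-chromen-4-one | COc1cc(-c2cc(=O)c3c(OC)c(OC)c(OC)c(OC)c3o2)c(OC)c(O)c1OC | target |

## Step count and risks

Total step count: 7.
Longest linear sequence: 5 (steps 1, 2, 3, 4, 7).

**Step 7.**
- Risk: the 4-carbonyl/5-methoxy pair may chelate the metal and pull metalation toward C3. The stabilised C2–zinc species may also transmetalate slowly onto the hindered, electron-rich aryl palladium.
- Fallback: it sets out from 6 and comes back at 17.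
- LiTMP is added at −78 °C to a THF solution holding both 6 and B(OiPr)3. The kinetically formed 2-lithio-5,6,7,8-tetramethoxy-4H-chromen-4-one F1 is then trapped at once as lithium triisopropoxy(5,6,7,8-tetramethoxy-4-oxo-4H-chromen-2-yl)borate F2.
- This salt keeps the reversed polarity at C2, and its regiochemistry can be checked by NMR.
- It is joined to the free phenol 13 by Suzuki–Miyaura coupling (Pd(OAc)2, XPhos, aq K3PO4, THF, 40 °C). That coupling tolerates the OH and gives 17 directly.

**Step 6.**
- Risk: the central methoxy group para to C5 is twisted out of conjugation, so the C5/C4 preference may be smaller than expected. Any unacylated phenol would iodinate at C4.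
- Fallback: it sets out from 10 and comes back at 13.
- Halogenation is replaced by site-selective C–H thianthrenation, which discriminates far more sharply for the position para to the best donor.
- Thianthrene S-oxide, (CF3CO)2O (which again makes 11 in the flask) and HBF4·OEt2 in MeCN at 0 °C give 5-[2,4,5-trimethoxy-3-(trifluoroacetoxy)phenyl]-5H-thianthren-5-ium tetrafluoroborate F3.
- Aqueous bicarbonate work-up gives crystalline 5-(3-hydroxy-2,4,5-trimethoxyphenyl)-5H-thianthren-5-ium tetrafluoroborate F4, which can be freed of any isomer by recrystallisation.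
- LiI, Cu(MeCN)4BF4 and catalytic Ru(bpy)3(PF6)2 under blue light in MeCN then exchange the sulfonium group for iodine to give 13.

**Step 3.**
- Risk: the bromide is flanked on both sides and sits on a very electron-rich phenoxide, so hydrodebromination back to 2 can compete.
- Fallback: it sets out from 2, bypasses 3, and comes back at 4.
- The oxygen is introduced through a carbon placeholder. Rieche formylation (Cl2CHOMe, TiCl4, CH2Cl2, 0 °C) at the only free ring position gives 3-acetyl-2-hydroxy-4,5,6-trimethoxybenzaldehyde F5.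
- Dakin oxidation (H2O2, aq NaOH, 0 °C) passes through 3-acetyl-2-hydroxy-4,5,6-trimethoxyphenyl formate F6 to 1-(2,3-dihydroxy-4,5,6-trimethoxyphenyl)ethan-1-one F7.
- MeI (1.0 equiv) and K2CO3 in acetone methylate only the hydroxyl that is not hydrogen-bonded to the ketone, which gives 4.

## Further compounds

F1 | step 7 | 2-lithio-5,6,7,8-tetramethoxy-4H-chromen-4-one | [Li]c1cc(=O)c2c(OC)c(OC)c(OC)c(OC)c2o1
F2 | step 7 | lithium triisopropoxy(5,6,7,8-tetramethoxy-4-oxo-4H-chromen-2-yl)borate | [Li+].CC(C)O[B-](OC(C)C)(OC(C)C)c1cc(=O)c2c(OC)c(OC)c(OC)c(OC)c2o1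
F3 | step 6 | 5-[2,4,5-trimethoxy-3-(trifluoroacetoxy)phenyl]-5H-thianthren-5-ium tetrafluoroborate | O=C(Oc1c(OC)c(OC)cc([S+]2c3ccccc3Sc3ccccc23)c1OC)C(F)(F)F.F[B-](F)(F)F
F4 | step 6 | 5-(3-hydroxy-2,4,5-trimethoxyphenyl)-5H-thianthren-5-ium tetrafluoroborate | Oc1c(OC)c(OC)cc([S+]2c3ccccc3Sc3ccccc23)c1OC.F[B-](F)(F)F
F5 | step 3 | 3-acetyl-2-hydroxy-4,5,6-trimethoxybenzaldehyde | CC(=O)c1c(O)c(C=O)c(OC)c(OC)c1OC
F6 | step 3 | 3-acetyl-2-hydroxy-4,5,6-trimethoxyphenyl formate | CC(=O)c1c(O)c(OC=O)c(OC)c(OC)c1OC
F7 | step 3 | 1-(2,3-dihydroxy-4,5,6-trimethoxyphenyl)ethan-1-one | CC(=O)c1c(O)c(O)c(OC)c(OC)c1OC
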